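**Retrosynthetic overview**
- Target: (2S,3S,5S)-7-(4-hydroxy-3-methoxyphenyl)-1-(4-hydroxyphenyl)heptane-2,3,5-triol, all-syn. C1 is the CH2 on ring B (4-hydroxyphenyl), C7 the CH2 on ring A (guaiacyl). O3 and O5 are the oxygens on C3 and C5.
- Enabling feature: C7 stands 1,3 to O5 and 1,5 to O3. The atoms O3–C3–C4–C5(=O5)–C6=C7 can therefore be closed to one six-membered 2,3-dihydro-4H-pyran-4-one ring, in which C7 is a masked formyl (vinylogous acyl) carbon that can trade its heteroatom for ring A.
- Key disconnection ring A–C7: amine-relayed arylative opening of that ring (pyrrolidine, then aryl Grignard reagent, Benary addition–elimination) gives the open E-enone with O3–H as the only free hydroxyl. O3–H then sets C5 (Narasaka–Prasad reduction), and one hydrogenation ends the route.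
- The pyranone is the only ring formed and is temporary; rings A and B are bought. It comes from a chelation-controlled hetero-Diels–Alder reaction that sets C3 and brings in C4–C7 as a siloxydiene.
- Ring B, C1, C2 (S, oxygen in place of nitrogen with retention) and C3 are the nine carbons of L-tyrosine.

Key step: step 6

Assumption: O-benzyl-L-tyrosine (peptide-synthesis grade), (E)-1-methoxy-3-(trimethylsilyloxy)buta-1,3-diene and 4-bromo-2-methoxyphenol are taken as purchasable.

Step 1
Reactants: 1 O-benzyl-L-tyrosine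
Product: 2 (S)-3-[4-(benzyloxy)phenyl]-2-hydroxypropanoic acid
Conditions: NaNO2, 1 M H2SO4, H2O–1,4-dioxane, 0 → 25 °C
Reagents that add atoms: water, O
Why: Diazotization of an α-amino acid, in which the diazonium group is displaced by the neighbouring carboxylate (α-lactone) and the lactone is opened by water, so two inversions add up to retention and C2 should keep the S configuration of L-tyrosine.

Step 2
Reactants: 2 (S)-3-[4-(benzyloxy)phenyl]-2-hydroxypropanoic acid
Product: 3 benzyl (S)-2-(benzyloxy)-3-[4-(benzyloxy)phenyl]propanoate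
Conditions: BnBr (3 equiv), Ag2O (2 equiv), n-Bu4NI (cat.), CH2Cl2, 4 Å MS, 25 °C, dark
Reagents that add atoms: benzyl bromide, BrCc1ccccc1
Why: Purdie-type alkylation with Ag2O benzylates the carboxyl and the hydroxyl group in one operation under non-basic conditions, so the α-stereocentre C2 is not enolized.

Step 3
Reactants: 3 benzyl (S)-2-(benzyloxy)-3-[4-(benzyloxy)phenyl]propanoate
Product: 4 (S)-2-(benzyloxy)-3-[4-(benzyloxy)phenyl]propanal
Conditions: i-Bu2AlH (1.1 equiv), CH2Cl2, −78 °C; then aq. potassium sodium tartrate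
Reagents that add atoms: none
Why: Partial ester reduction with i-Bu2AlH, in which the aluminium hemiacetal, stabilised by chelation to the α-benzyloxy oxygen, should survive at −78 °C and collapse to the aldehyde only on work-up, with C2 untouched.

Step 4
Reactants: 4 (S)-2-(benzyloxy)-3-[4-(benzyloxy)phenyl]propanal; 5 (E)-1-methoxy-3-(trimethylsilyloxy)buta-1,3-diene
Product: 7 (2S)-2-[(1S)-1-(benzyloxy)-2-[4-(benzyloxy)phenyl]ethyl]-2,3-dihydro-4H-pyran-4-one, via cycloadduct 6 (not isolated)
Conditions: MgBr2·OEt2 (2 equiv), CH2Cl2, −78 → −20 °C; then CF3CO2H (cat.), CH2Cl2, 0 °C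
Reagents that add atoms: none
Why: Lewis acid promoted hetero-Diels–Alder cyclocondensation of a 1-alkoxy-3-siloxydiene with an aldehyde, in which magnesium ties the carbonyl and the C2 benzyloxy oxygen into a five-membered Cram chelate, the diene attacks the face that bears only the C2 hydrogen and so should set C3 as S (2,3-syn), and acid then expels methanol and the silyl group from 6 (or from its open Mukaiyama aldol isomer) to leave the vinylogous ester ring.

Step 5
Reactants: 8 4-bromo-2-methoxyphenol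
Product: 9 1-(benzyloxy)-4-bromo-2-methoxybenzene
Conditions: BnBr, K2CO3, DMF, 25 °C
Reagents that add atoms: benzyl bromide, BrCc1ccccc1
Why: Williamson ether synthesis on the phenoxide masks the acidic phenol so that the bromide can be turned into a Grignard reagent.

Step 6
Reactants: 7 (2S)-2-[(1S)-1-(benzyloxy)-2-[4-(benzyloxy)phenyl]ethyl]-2,3-dihydro-4H-pyran-4-one; 9 1-(benzyloxy)-4-bromo-2-methoxybenzene
Product: 13 (1E,5S,6S)-6-(benzyloxy)-1-[4-(benzyloxy)-3-methoxyphenyl]-7-[4-(benzyloxy)phenyl]-5-hydroxyhept-1-en-3-one, via open enaminone 10 (not isolated), via aryl Grignard reagent 11 (not isolated), via β-amino ketone 12 (not isolated)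
Conditions: 7, pyrrolidine (1.2 equiv), THF, 25 °C, excess amine evaporated; then 11 (2.5 equiv, made from 9, Mg turnings, I2 cat., THF, 40 °C), THF, −40 → 0 °C; then 1 M HCl, 0 → 25 °C
Reagents that add atoms: none
Why: The step strings together two known reaction types in one flask, the amine opening of a cyclic vinylogous ester (as with chromones and 4-pyranones) and the Benary reaction (conjugate addition of a Grignard reagent to a β-amino vinyl ketone followed by loss of the amine). Pyrrolidine adds to C7 of 7, the ring oxygen O3 leaves as the tethered alkoxide and the open E-enaminone 10 forms as the thermodynamic product; the first equivalent of 11 then only deprotonates O3–H and the second attacks C7, the iminium-like end of the push–pull system O=C5–C6=C7–N, to give a magnesium enolate that holds its amine until the quench. Acid turns this into β-amino ketone 12, which loses pyrrolidine (E1cB, helped by the electron-rich ring A) to give the conjugated E-enone 13, so that opening of the temporary ring, formation of the ring A–C7 bond, removal of the activating group and release of O3–H as the only free hydroxyl fall into one operation. No ring is closed and no lasting stereocentre is made: C7 of 12 is a mixture that the elimination erases, and C2 and C3 are not enolizable positions, C3 being held as a chelated magnesium alkoxide whose retro-aldol cleavage would have to expel a poor vinylogous amide enolate. The step needs 1,4- over 1,2-attack, which the amide-type donation of nitrogen secures by deactivating C5 (the reason for the passage through 10, since the vinylogous ester 7 itself would be attacked at C5); single over double arylation, secured because no enone is set free while 11 is present; and elimination over re-closure of O3 onto C7, secured by a short cold quench because the 6-endo oxa-Michael closure needs stronger acid.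

Step 7
Reactants: 13 (1E,5S,6S)-6-(benzyloxy)-1-[4-(benzyloxy)-3-methoxyphenyl]-7-[4-(benzyloxy)phenyl]-5-hydroxyhept-1-en-3-one
Product: 15 (1E,3R,5S,6S)-6-(benzyloxy)-1-[4-(benzyloxy)-3-methoxyphenyl]-7-[4-(benzyloxy)phenyl]hept-1-ene-3,5-diol, via diethylboron chelate 14 (not isolated)
Conditions: Et2BOMe (1.2 equiv), THF–MeOH 4:1, −78 °C; NaBH4, −78 °C; then pH 7 buffer, 30% H2O2, MeOH, 0 °C
Reagents that add atoms: none
Why: Narasaka–Prasad reduction, in which Et2BOMe binds O3 and the C5 carbonyl in the six-membered half-chair chelate 14 and external hydride attacks axially, should give the 3,5-syn diol by 1,2-reduction of the enone (new centre at chain C5, called 3R in this name only because the alkene carbon outranks C4).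

Step 8
Reactants: 15 (1E,3R,5S,6S)-6-(benzyloxy)-1-[4-(benzyloxy)-3-methoxyphenyl]-7-[4-(benzyloxy)phenyl]hept-1-ene-3,5-diol
Product: 16 (2S,3S,5S)-7-(4-hydroxy-3-methoxyphenyl)-1-(4-hydroxyphenyl)heptane-2,3,5-triol
Conditions: H2 (1 atm), 10% Pd/C, EtOAc–EtOH, 25 °C
Reagents that add atoms: none
Why: Heterogeneous catalytic hydrogenation saturates C6=C7 and hydrogenolyses the three benzyl ethers in one operation under neutral conditions, and since no carbinol centre is benzylic or allylic once the alkene is reduced, C2, C3 and C5 should stay S,S,S.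

**Compound list**
1 | O-benzyl-L-tyrosine, (S)-2-amino-3-[4-(benzyloxy)phenyl]propanoic acid | N[C@@H](Cc1ccc(OCc2ccccc2)cc1)C(=O)O | starting material
2 | (S)-3-[4-(benzyloxy)phenyl]-2-hydroxypropanoic acid | O[C@@H](Cc1ccc(OCc2ccccc2)cc1)C(=O)O | intermediate
3 | benzyl (S)-2-(benzyloxy)-3-[4-(benzyloxy)phenyl]propanoate | C(c1ccccc1)O[C@@H](Cc1ccc(OCc2ccccc2)cc1)C(=O)OCc1ccccc1 | intermediate
4 | (S)-2-(benzyloxy)-3-[4-(benzyloxy)phenyl]propanal | C(c1ccccc1)O[C@@H](Cc1ccc(OCc2ccccc2)cc1)C=O | intermediate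
5 | (E)-1-methoxy-3-(trimethylsilyloxy)buta-1,3-diene | CO/C=C/C(=C)O[Si](C)(C)C | starting material
6 | (2S)-2-[(1S)-1-(benzyloxy)-2-[4-(benzyloxy)phenyl]ethyl]-6-methoxy-4-(trimethylsilyloxy)-3,6-dihydro-2H-pyran, mixture at ring C6 | COC1C=C(O[Si](C)(C)C)C[C@H](O1)[C@@H](OCc1ccccc1)Cc1ccc(OCc2ccccc2)cc1 | intermediate
7 | (2S)-2-[(1S)-1-(benzyloxy)-2-[4-(benzyloxy)phenyl]ethyl]-2,3-dihydro-4H-pyran-4-one | O=C1C=CO[C@@H](C1)[C@@H](OCc1ccccc1)Cc1ccc(OCc2ccccc2)cc1 | intermediate
8 | 4-bromo-2-methoxyphenol | COc1cc(Br)ccc1O | starting material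
9 | 1-(benzyloxy)-4-bromo-2-methoxybenzene | COc1cc(Br)ccc1OCc1ccccc1 | intermediate
10 | (1E,5S,6S)-6-(benzyloxy)-7-[4-(benzyloxy)phenyl]-5-hydroxy-1-(pyrrolidin-1-yl)hept-1-en-3-one | O=C(/C=C/N1CCCC1)C[C@H](O)[C@@H](OCc1ccccc1)Cc1ccc(OCc2ccccc2)cc1 | intermediate
11 | [4-(benzyloxy)-3-methoxyphenyl]magnesium bromide | COc1cc([Mg]Br)ccc1OCc1ccccc1 | intermediate
12 | (5S,6S)-6-(benzyloxy)-1-[4-(benzyloxy)-3-methoxyphenyl]-7-[4-(benzyloxy)phenyl]-5-hydroxy-1-(pyrrolidin-1-yl)heptan-3-one, mixture at C1 | COc1cc(C(CC(=O)C[C@H](O)[C@@H](OCc2ccccc2)Cc2ccc(OCc3ccccc3)cc2)N2CCCC2)ccc1OCc1ccccc1 | intermediate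
13 | (1E,5S,6S)-6-(benzyloxy)-1-[4-(benzyloxy)-3-methoxyphenyl]-7-[4-(benzyloxy)phenyl]-5-hydroxyhept-1-en-3-one | COc1cc(/C=C/C(=O)C[C@H](O)[C@@H](OCc2ccccc2)Cc2ccc(OCc3ccccc3)cc2)ccc1OCc1ccccc1 | intermediate
14 | O3-diethylboryl derivative of 13, boron chelated to the C5 carbonyl | CCB(CC)O[C@@H](CC(=O)/C=C/c1ccc(OCc2ccccc2)c(OC)c1)[C@@H](OCc1ccccc1)Cc1ccc(OCc2ccccc2)cc1 | intermediate
15 | (1E,3R,5S,6S)-6-(benzyloxy)-1-[4-(benzyloxy)-3-methoxyphenyl]-7-[4-(benzyloxy)phenyl]hept-1-ene-3,5-diol | COc1cc(/C=C/[C@H](O)C[C@H](O)[C@@H](OCc2ccccc2)Cc2ccc(OCc3ccccc3)cc2)ccc1OCc1ccccc1 | intermediate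
16 | (2S,3S,5S)-7-(4-hydroxy-3-methoxyphenyl)-1-(4-hydroxyphenyl)heptane-2,3,5-triol | COc1cc(CC[C@H](O)C[C@H](O)[C@@H](O)Cc2ccc(O)cc2)ccc1O | target

**Step count and risks**
Total step count: 8. Longest linear sequence: 7 (steps 1–4, 6–8).

Steps most likely to fail:

Step 6. The Grignard reagent may attack the C5 carbonyl instead of C7, the amine may leave too slowly, or O3 may close back onto C7 during the acidic quench. Fallback: it sets out from aldehyde 4 and leaves out the pyranone and the amine. A chelation-controlled Mukaiyama aldol reaction of 4 with 2-(trimethylsilyloxy)buta-1,3-diene (MgBr2·OEt2, CH2Cl2, −78 °C) should give the vinyl ketone (5S,6S)-6-(benzyloxy)-7-[4-(benzyloxy)phenyl]-5-hydroxyhept-1-en-3-one F1. A Mizoroki–Heck reaction of this ketone with bromide 9 (Pd2(dba)3, P(t-Bu)3, Cy2NMe, 1,4-dioxane, 25–40 °C) makes the same ring A–C7 bond and comes back to the route at enone 13.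

Step 4. Facial selectivity may be poor if part of the reaction runs through the non-chelated aldehyde, and 4 may epimerize at C2 on the Lewis acid during the slower cyclocondensation. Fallback: it sets out from 4 and builds C4–C7 stepwise.
- A Keck-type chelation-controlled allylation (allyltributylstannane, MgBr2·OEt2, CH2Cl2, −78 °C) should give (2S,3S)-2-(benzyloxy)-1-[4-(benzyloxy)phenyl]hex-5-en-3-ol F2.
- Tsuji–Wacker oxidation (PdCl2, CuCl, O2, DMF–H2O) should give (4S,5S)-5-(benzyloxy)-6-[4-(benzyloxy)phenyl]-4-hydroxyhexan-2-one F3.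
- Double deprotonation (LiN(i-Pr)2, 2.2 equiv, THF, −78 °C) and Claisen formylation at the methyl group with 2,2,2-trifluoroethyl formate should give (5S,6S)-6-(benzyloxy)-7-[4-(benzyloxy)phenyl]-5-hydroxy-3-oxoheptanal F4.
- Acid-catalysed cyclodehydration (TsOH cat., CH2Cl2) comes back to the route at pyranone 7.

Step 8. The allylic C5 hydroxyl of the electron-rich cinnamyl-type alcohol may be lost by hydrogenolysis before C6=C7 is saturated. Fallback: it sets out from enone 13 and removes the alkene before the carbinol exists.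
- Conjugate reduction with [(PPh3)CuH]6 (toluene, 25 °C) should give (5S,6S)-6-(benzyloxy)-1-[4-(benzyloxy)-3-methoxyphenyl]-7-[4-(benzyloxy)phenyl]-5-hydroxyheptan-3-one F5.
- Narasaka–Prasad reduction (Et2BOMe, NaBH4, THF–MeOH, −78 °C) should give (3S,5S,6S)-6-(benzyloxy)-1-[4-(benzyloxy)-3-methoxyphenyl]-7-[4-(benzyloxy)phenyl]heptane-3,5-diol F6.
- Plain hydrogenolysis of the three benzyl ethers (H2, 10% Pd/C, EtOH) comes back to the route at target 16.

**Further compounds**
F1 | step 6 | (5S,6S)-6-(benzyloxy)-7-[4-(benzyloxy)phenyl]-5-hydroxyhept-1-en-3-one | C=CC(=O)C[C@H](O)[C@@H](OCc1ccccc1)Cc1ccc(OCc2ccccc2)cc1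
F2 | step 4 | (2S,3S)-2-(benzyloxy)-1-[4-(benzyloxy)phenyl]hex-5-en-3-ol | C=CC[C@H](O)[C@@H](OCc1ccccc1)Cc1ccc(OCc2ccccc2)cc1
F3 | step 4 | (4S,5S)-5-(benzyloxy)-6-[4-(benzyloxy)phenyl]-4-hydroxyhexan-2-one | CC(=O)C[C@H](O)[C@@H](OCc1ccccc1)Cc1ccc(OCc2ccccc2)cc1
F4 | step 4 | (5S,6S)-6-(benzyloxy)-7-[4-(benzyloxy)phenyl]-5-hydroxy-3-oxoheptanal | O=CCC(=O)C[C@H](O)[C@@H](OCc1ccccc1)Cc1ccc(OCc2ccccc2)cc1
F5 | step 8 | (5S,6S)-6-(benzyloxy)-1-[4-(benzyloxy)-3-methoxyphenyl]-7-[4-(benzyloxy)phenyl]-5-hydroxyheptan-3-one | COc1cc(CCC(=O)C[C@H](O)[C@@H](OCc2ccccc2)Cc2ccc(OCc3ccccc3)cc2)ccc1OCc1ccccc1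
F6 | step 8 | (3S,5S,6S)-6-(benzyloxy)-1-[4-(benzyloxy)-3-methoxyphenyl]-7-[4-(benzyloxy)phenyl]heptane-3,5-diol | COc1cc(CC[C@H](O)C[C@H](O)[C@@H](OCc2ccccc2)Cc2ccc(OCc3ccccc3)cc2)ccc1OCc1ccccc1
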